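## The problem

The target 20 is a (2S)-flavanone: rings A and C form a 5,7-dihydroxychroman-4-one, catechol ring B sits on C2, and C6 carries an (S,E)-3,7-dimethylocta-1,6-dienyl chain between the two ring A hydroxyls. The two stereocentres, C2 and C3' of the chain, lie on opposite sides of ring A and cannot control each other. C3' therefore has to arrive ready-made, and C2 has to be set by a reagent or an enantiopure building block. The chain must be placed at C6 and not at C8, which substitution of a preformed 5,7-dioxygenated flavanone does not guarantee. Several parts are fragile: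

- C2 is lost by retro-oxa-Michael opening to the 2'-hydroxychalcone once the ketone is free and base is present.
- The C1'=C2' styrene, flanked by two phenolic oxygens, protonates easily; the resulting C1' cation is placed for six-membered cation–olefin cyclisation onto the C6'=C7' alkene.
- C3' is allylic, and the catechol is oxidation-prone.

The enabling feature is the 1,3-relation of the C4 carbonyl and the oxygen-bearing C2 through the C3 methylene. If C4 is a ring A acyl anion equivalent, C3–C4 can be made by attack on the CH2 carbon of a ring B aryl oxirane that already carries the C2 configuration. The O1–C2 bond then closes from the ring A phenol next to C4.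

## Retrosynthesis

**20 back to 18 and 17 (no skeletal bond cut).** The four phenols are masked as methoxymethyl (MOM) ethers in 18 and the C4 ketone as a 1,3-dithiane in 17. The ketone is released only after ring C is closed, so no intermediate before 18 can open to a chalcone. The MOM groups are removed last by silyl transfer through the tetrakis(trimethylsilyl) ether 19, without protic acid, because of the acid-sensitive styrene and alkene.

**17 back to 16 (cut O1–C2).** The alternative closure of this bond, oxa-Michael addition in a chalcone, forms C2 at a trigonal carbon with no inherent control. Cutting at an sp3 carbinol allows a Mitsunobu etherification with inversion, so the (R)-carbinol 16 gives (2S)-17. Compound 16 has a single free phenol, para to the chain, so only the 6-substituted flavanone can form.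

**16 back to 10 and 14 (cut C3–C4, the key disconnection).** Cutting C2–C3 instead would mean an acetophenone aldol that is hard to control in absolute sense and gives a dehydration-prone β-hydroxy ketone. Cutting C4–C4a would mean an acylation of ring A under acid with C6/C8 ambiguity. The C3–C4 cut divides the molecule into the ring A dithiane 10 and the ring B oxirane 14, which are of similar size. It requires the dilithio species 15 to attack the oxirane CH2 and leave the benzylic C–O bond untouched.

**10 back to 9 and 8 (thioacetal; cut C4–C4a).** The formyl carbon of aldehyde 9 is introduced by ortho-formylation of phenol 8. The two ortho positions of 8 are equivalent by symmetry, so one aldehyde results and the oxygen para to the chain becomes O1. The forward steps must spare the MOM ethers and both alkenes.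

**8 back to 7, 6, and 3 plus 4 (cut C1'=C2' and C6–C1').** The E-styrene of 7 comes from dehydration of benzylic alcohol 6, which has β-hydrogens only on C2'. Alcohol 6 comes from aryllithium 5 and (S)-citronellal 4. The aldehyde carbon of 4 becomes C1', and its β-stereocentre becomes C3' without being touched. Arene 3 is lithiated only between its two MOM ethers. A Heck or cross-coupling entry would put the E-geometry and C3' at the mercy of β-hydride elimination.

**3 back to 2 and 1.** Phloroglucinol 1 is monosilylated to 2 and the remaining phenols are converted to MOM ethers. The silyl group marks the oxygen that becomes O1.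

**14 back to 13, 12 and 11.** The oxirane comes from chloroketone 12 by asymmetric transfer hydrogenation to chlorohydrin 13 and base closure. Ketone 12 is the bis-MOM ether of commercial 2-chloro-3',4'-dihydroxyacetophenone 11. The C2 stereocentre is thus set catalytically on a small molecule.

## Roads not taken

**Alternative 1:** Ring A is cut at C5–C6, C7–C8 and C4a–C5 and built by benzannulation. Wolff rearrangement of the diazo ketone A1, a (2S)-2-aryl-6-diazoacetyl-2,3-dihydropyran-4-one, would give a vinylketene. This adds the siloxy enyne A2 by (2+2) cycloaddition; four-electron ring opening and six-electron electrocyclisation then deliver the flavanone A3 (5-OH free, 7-O-triisopropylsilyl, ring B as bis-silyl ether).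
- Merits: the substitution pattern of ring A is fixed by construction. The all-silyl protection would allow a fluoride endgame, which is gentler on the styrene than the MOM removal of the chosen plan; in that respect this road is better.
- Weak points: A1 needs C2 set early on a dihydropyranone that can itself open by β-elimination, and then has to survive the heat or light of the Wolff step. A2 is a sensitive conjugated ynol ether needing several steps from the chain. The enyne offers the ketene a second reactive π-system.
- Comparison: the chosen plan answers the endgame advantage with a non-protic MOM cleavage. Its fragments are each reached in at most seven steps, and the C2 stereocentre is exposed to only four steps after it enters the main chain.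

**Alternative 2:** The C6–C1' bond is cut. Zerovalent palladium formed from Pd(OAc)2 would insert into the C–I bond of the iodoflavanone A4, add to the terminal alkene of (S)-β-citronellene A5 and give the tris-MOM flavanone A6 after β-hydride elimination.
- Merits: this is the most convergent plan. The chain enters last and never meets strong base, and if a preformed flavanone core can be iodinated cleanly, the step count would be clearly lower than in the chosen plan.
- Weak points: iodination of a 5-hydroxy-7-alkoxyflavanone does not reliably choose C6 over C8. After carbopalladation the palladium at C2' has β-hydrogens on both C1' and C3'; elimination toward C3' gives the allyl isomer and erases the stereocentre, and reinsertion of the palladium hydride can move the double bond. The base and heat of the coupling act on a free flavanone whose C2 opens to the chalcone.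
- Comparison: the chosen plan is longer. In return the chain position is fixed by symmetry, the E-alkene comes from an elimination with only one possible regiochemistry, and C2 never meets hot base.

**Alternative 3:** The C3'–C4' bond is cut. A chiral pybox complex of NiCl2·glyme (a divalent nickel precatalyst) would couple the racemic allylic chloride A7 with the homoprenylzinc bromide A8 in an enantioconvergent Negishi reaction to give the styrene A9. A9 is identical with compound 7 of the chosen route.
- Merits: C3' is set by the catalyst, either enantiomer is available, and the result does not depend on the enantiomeric purity of a commercial terpene. This is a real advantage over the chiral-pool approach.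
- Weak points: A7 is a secondary allylic chloride conjugated to a trioxygenated arene. It should ionise and transpose readily, and its preparation costs more steps than the two that lead from 3 to 7. The road addresses only the chain and leaves ring C and C2 open, so it is an alternative entry to 7, not a full plan.
- Comparison: the chosen plan obtains C3' in two steps from (S)-citronellal 4. It would adopt this coupling only if the purity of the aldehyde proved limiting.

Key step: step 10

Assumption: commercial (S)-citronellal of high enantiomeric purity is used; the route neither raises nor lowers the purity at C3'.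
Assumption: the (R,R)-TsDPEN ligand, which gives (R)-1-arylethanols from aryl methyl ketones, is taken to give the spatially analogous chlorohydrin, labelled S because CH2Cl outranks aryl; if the sense proved opposite, the enantiomeric ligand would be used.

## Route

Step 1
Reactants: 1 phloroglucinol
Product: 2 5-(triisopropylsilyloxy)benzene-1,3-diol
Conditions: TIPSCl (1 equiv), imidazole, DMF, 0 °C → rt; 1 in threefold excess
Reagents that add atoms: triisopropylsilyl chloride, CC(C)[Si](Cl)(C(C)C)C(C)C
Why: Statistical monosilylation of a symmetrical triol; the excess of cheap 1 suppresses bis-silylation and is washed out with water.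

Step 2
Reactants: 2 5-(triisopropylsilyloxy)benzene-1,3-diol
Product: 3 1,3-bis(methoxymethoxy)-5-(triisopropylsilyloxy)benzene
Conditions: MOMCl (2.5 equiv), i-Pr2NEt, CH2Cl2, 0 °C → rt
Reagents that add atoms: chloromethyl methyl ether, COCCl
Why: Standard O-alkylation of phenols to MOM ethers; the aryl silyl ether is stable to amine base.

Step 3
Reactants: 3 1,3-bis(methoxymethoxy)-5-(triisopropylsilyloxy)benzene; 4 (S)-citronellal
Product: 6 (3S)-1-[2,6-bis(methoxymethoxy)-4-(triisopropylsilyloxy)phenyl]-3,7-dimethyloct-6-en-1-ol (both C1 epimers), via aryllithium 5 (not isolated)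
Conditions: n-BuLi (1.1 equiv), THF, 0 °C; then 4, −78 → 0 °C; aq. NH4Cl
Reagents that add atoms: none
Why: Directed ortho-metalation occurs at the position flanked by both MOM ethers, and the aryllithium adds 1,2 to the aldehyde at low temperature; the stereocentre of 4 is β to the carbonyl and is not affected, and the new carbinol centre is removed in step 4.

Step 4
Reactants: 6 (3S)-1-[2,6-bis(methoxymethoxy)-4-(triisopropylsilyloxy)phenyl]-3,7-dimethyloct-6-en-1-ol
Product: 7 (S,E)-2-(3,7-dimethylocta-1,6-dienyl)-1,3-bis(methoxymethoxy)-5-(triisopropylsilyloxy)benzene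
Conditions: Burgess reagent (1.5 equiv), toluene, 50 °C
Reagents that add atoms: none
Why: Burgess dehydration under neutral conditions; the only β-hydrogens are on C2', so only the conjugated styrene can form, and the sulfamate counter-ion removes the proton within the ion pair to give the more stable E-alkene before the distant alkene can intervene.

Step 5
Reactants: 7 (S,E)-2-(3,7-dimethylocta-1,6-dienyl)-1,3-bis(methoxymethoxy)-5-(triisopropylsilyloxy)benzene
Product: 8 4-[(S,E)-3,7-dimethylocta-1,6-dienyl]-3,5-bis(methoxymethoxy)phenol
Conditions: TBAF (1.1 equiv), THF, 0 °C; aq. NH4Cl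
Reagents that add atoms: none
Why: Fluoride cleavage of an aryl silyl ether; MOM ethers and both alkenes are inert.

Step 6
Reactants: 8 4-[(S,E)-3,7-dimethylocta-1,6-dienyl]-3,5-bis(methoxymethoxy)phenol
Product: 9 3-[(S,E)-3,7-dimethylocta-1,6-dienyl]-6-hydroxy-2,4-bis(methoxymethoxy)benzaldehyde
Conditions: MgCl2, Et3N, (CH2O)n, MeCN, reflux
Reagents that add atoms: paraformaldehyde (formaldehyde), C=O
Why: Casnati–Skattebøl ortho-formylation through the magnesium phenoxide is ortho-specific, and the two ortho positions of 8 are equivalent, so a single salicylaldehyde should form; the weakly Lewis acidic, basic medium spares MOM ethers and alkenes.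

Step 7
Reactants: 9 3-[(S,E)-3,7-dimethylocta-1,6-dienyl]-6-hydroxy-2,4-bis(methoxymethoxy)benzaldehyde
Product: 10 2-{3-[(S,E)-3,7-dimethylocta-1,6-dienyl]-6-hydroxy-2,4-bis(methoxymethoxy)phenyl}-1,3-dithiane
Conditions: HS(CH2)3SH (1.2 equiv), Hf(OTf)4 (1 mol%), CH2Cl2, rt, dark
Reagents that add atoms: propane-1,3-dithiol, SCCCS
Why: Lewis-acid-catalysed dithioacetalisation of an aryl aldehyde; a low loading of a metal triflate is known to leave acid-labile protecting groups intact, and the electron-rich ring stabilises the thionium intermediate.

Step 8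
Reactants: 11 2-chloro-3',4'-dihydroxyacetophenone
Product: 12 1-[3,4-bis(methoxymethoxy)phenyl]-2-chloroethan-1-one
Conditions: MOMCl (2.5 equiv), then i-Pr2NEt added slowly, CH2Cl2, 0 °C → rt
Reagents that add atoms: chloromethyl methyl ether, COCCl
Why: MOM ether formation; MOMCl is present in excess before the base is added and is a far better electrophile than the phenacyl chloride, so self-alkylation of the catechol should not compete.

Step 9
Reactants: 12 1-[3,4-bis(methoxymethoxy)phenyl]-2-chloroethan-1-one
Product: 14 (S)-2-[3,4-bis(methoxymethoxy)phenyl]oxirane, via (S)-chlorohydrin 13 (not isolated)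
Conditions: RuCl[(R,R)-TsDPEN](p-cymene) (0.5 mol%), HCO2H/Et3N (5:2), EtOAc, rt; then 2 M aq. NaOH, i-PrOH, 0 °C; used crude
Reagents that add atoms: none
Why: Noyori asymmetric transfer hydrogenation of an α-chloro aryl ketone sets the carbinol centre through the ligand-controlled six-membered hydride-transfer transition state, and intramolecular Williamson closure then gives the oxirane without touching that centre, so (S)-13 gives (S)-14.

Step 10
Reactants: 10 2-{3-[(S,E)-3,7-dimethylocta-1,6-dienyl]-6-hydroxy-2,4-bis(methoxymethoxy)phenyl}-1,3-dithiane; 14 (S)-2-[3,4-bis(methoxymethoxy)phenyl]oxirane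
Product: 16 (1R)-1-[3,4-bis(methoxymethoxy)phenyl]-2-{2-[3-((S,E)-3,7-dimethylocta-1,6-dienyl)-6-hydroxy-2,4-bis(methoxymethoxy)phenyl]-1,3-dithian-2-yl}ethan-1-ol, via dilithio dithiane 15 (not isolated)
Conditions: n-BuLi (2.05 equiv), THF, −78 → −20 °C; then 14 (1.2 equiv), −78 → 0 °C; aq. NH4Cl
Reagents that add atoms: none
Why: Two equivalents of n-BuLi remove first the phenolic proton and then the dithiane C2–H, whose carbanion is stabilised by both sulfur atoms and held by the neighbouring OLi and OMOM oxygens; it attacks the CH2 carbon of oxirane 14 in an SN2 opening and forms the C3–C4 bond (Corey–Seebach umpolung). The closest known reaction type is the opening of enantiopure aryl oxiranes by dianions of 2-(2-hydroxyaryl)-1,3-dithianes on the way to flavanones. No ring closes and no stereocentre is created: the benzylic C–O bond of 14 is not touched, so the (S)-oxirane is carried over unchanged in space and is labelled R in 16 only because the new CH2 group ranks below aryl. The selectivity needed is attack at CH2 and not at the benzylic carbon, which the bulk of the tertiary carbanion, the ethereal solvent and the absence of added Lewis acid should secure. The phenoxide is a much weaker nucleophile than the carbanion at low temperature and should not compete for the oxirane. The dithiane C–H is more acidic than the allylic C3'–H and is presented to the base by chelation, so with no excess of n-BuLi the C3' centre and the styrene should be left alone. Because C4 remains a thioketal, the adduct has no enolisable ketone and cannot dehydrate or undergo retro-aldol cleavage before ring closure.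

Step 11
Reactants: 16 (1R)-1-[3,4-bis(methoxymethoxy)phenyl]-2-{2-[3-((S,E)-3,7-dimethylocta-1,6-dienyl)-6-hydroxy-2,4-bis(methoxymethoxy)phenyl]-1,3-dithian-2-yl}ethan-1-ol
Product: 17 (2S)-2-[3,4-bis(methoxymethoxy)phenyl]-6-[(S,E)-3,7-dimethylocta-1,6-dienyl]-5,7-bis(methoxymethoxy)spiro[chromane-4,2'-[1,3]dithiane]
Conditions: PPh3, DIAD, toluene, 0 °C → rt
Reagents that add atoms: none
Why: Intramolecular Mitsunobu etherification: the only free phenol displaces the oxyphosphonium group in a 6-exo-tet SN2 closure with inversion, so the (R)-carbinol gives the (2S) centre; the non-polar solvent and low temperature are chosen to disfavour ionisation at the electron-rich benzylic carbon.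

Step 12
Reactants: 17 (2S)-2-[3,4-bis(methoxymethoxy)phenyl]-6-[(S,E)-3,7-dimethylocta-1,6-dienyl]-5,7-bis(methoxymethoxy)spiro[chromane-4,2'-[1,3]dithiane]
Product: 18 (2S)-2-[3,4-bis(methoxymethoxy)phenyl]-6-[(S,E)-3,7-dimethylocta-1,6-dienyl]-5,7-bis(methoxymethoxy)chroman-4-one
Conditions: MeI (excess), CaCO3, MeCN/H2O (9:1), 40 °C
Reagents that add atoms: water, O
Why: Alkylative dithiane hydrolysis: S-methylation opens the thioketal to a thionium ion stabilised by the oxygenated ring, and water gives the ketone; the medium is buffered and non-oxidising, so alkenes, MOM ethers and the C2 centre (no free phenol, no strong base) should survive.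

Step 13
Reactants: 18 (2S)-2-[3,4-bis(methoxymethoxy)phenyl]-6-[(S,E)-3,7-dimethylocta-1,6-dienyl]-5,7-bis(methoxymethoxy)chroman-4-one
Product: 20 (2S)-2-(3,4-dihydroxyphenyl)-6-[(S,E)-3,7-dimethylocta-1,6-dienyl]-5,7-dihydroxychroman-4-one (CNP0230070.1), via tetrakis(trimethylsilyl) ether 19 (not isolated)
Conditions: TMSOTf (10 equiv), 2,2'-bipyridyl (15 equiv), MeCN, 0 °C → rt; then H2O, rt
Reagents that add atoms: none
Why: Silyl triflate with 2,2'-bipyridyl converts aryl MOM ethers into aryl trimethylsilyl ethers without free protic acid, and water then hydrolyses these to the phenols; this avoids protonation of the styrene and cation–olefin cyclisation of the chain, and there is no base to open ring C.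

## Compound list

1 | phloroglucinol (benzene-1,3,5-triol) | Oc1cc(O)cc(O)c1 | starting material
2 | 5-(triisopropylsilyloxy)benzene-1,3-diol | CC(C)[Si](Oc1cc(O)cc(O)c1)(C(C)C)C(C)C | intermediate
3 | 1,3-bis(methoxymethoxy)-5-(triisopropylsilyloxy)benzene | COCOc1cc(OCOC)cc(O[Si](C(C)C)(C(C)C)C(C)C)c1 | intermediate
4 | (S)-citronellal | CC(C)=CCC[C@H](C)CC=O | starting material
5 | [2,6-bis(methoxymethoxy)-4-(triisopropylsilyloxy)phenyl]lithium | [Li]c1c(OCOC)cc(O[Si](C(C)C)(C(C)C)C(C)C)cc1OCOC | intermediate
6 | (3S)-1-[2,6-bis(methoxymethoxy)-4-(triisopropylsilyloxy)phenyl]-3,7-dimethyloct-6-en-1-ol (both C1 epimers) | CC(C)=CCC[C@H](C)CC(O)c1c(OCOC)cc(O[Si](C(C)C)(C(C)C)C(C)C)cc1OCOC | intermediate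
7 | (S,E)-2-(3,7-dimethylocta-1,6-dienyl)-1,3-bis(methoxymethoxy)-5-(triisopropylsilyloxy)benzene | CC(C)=CCC[C@H](C)/C=C/c1c(OCOC)cc(O[Si](C(C)C)(C(C)C)C(C)C)cc1OCOC | intermediate
8 | 4-[(S,E)-3,7-dimethylocta-1,6-dienyl]-3,5-bis(methoxymethoxy)phenol | CC(C)=CCC[C@H](C)/C=C/c1c(OCOC)cc(O)cc1OCOC | intermediate
9 | 3-[(S,E)-3,7-dimethylocta-1,6-dienyl]-6-hydroxy-2,4-bis(methoxymethoxy)benzaldehyde | CC(C)=CCC[C@H](C)/C=C/c1c(OCOC)cc(O)c(C=O)c1OCOC | intermediate
10 | 2-{3-[(S,E)-3,7-dimethylocta-1,6-dienyl]-6-hydroxy-2,4-bis(methoxymethoxy)phenyl}-1,3-dithiane | CC(C)=CCC[C@H](C)/C=C/c1c(OCOC)cc(O)c(C2SCCCS2)c1OCOC | intermediate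
11 | 2-chloro-3',4'-dihydroxyacetophenone | O=C(CCl)c1ccc(O)c(O)c1 | starting material
12 | 1-[3,4-bis(methoxymethoxy)phenyl]-2-chloroethan-1-one | COCOc1ccc(C(=O)CCl)cc1OCOC | intermediate
13 | (S)-1-[3,4-bis(methoxymethoxy)phenyl]-2-chloroethan-1-ol | ClC[C@@H](O)c1ccc(OCOC)c(OCOC)c1 | intermediate
14 | (S)-2-[3,4-bis(methoxymethoxy)phenyl]oxirane | C1[C@H](c2ccc(OCOC)c(OCOC)c2)O1 | intermediate
15 | dilithio derivative of 10 (lithium phenoxide, 2-lithio-1,3-dithiane) | CC(C)=CCC[C@H](C)/C=C/c1c(OCOC)cc([O-])c([C-]2SCCCS2)c1OCOC.[Li+].[Li+] | intermediate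
16 | (1R)-1-[3,4-bis(methoxymethoxy)phenyl]-2-{2-[3-((S,E)-3,7-dimethylocta-1,6-dienyl)-6-hydroxy-2,4-bis(methoxymethoxy)phenyl]-1,3-dithian-2-yl}ethan-1-ol | CC(C)=CCC[C@H](C)/C=C/c1c(OCOC)cc(O)c(C2(C[C@H](c3ccc(OCOC)c(OCOC)c3)O)SCCCS2)c1OCOC | intermediate
17 | (2S)-2-[3,4-bis(methoxymethoxy)phenyl]-6-[(S,E)-3,7-dimethylocta-1,6-dienyl]-5,7-bis(methoxymethoxy)spiro[chromane-4,2'-[1,3]dithiane] | CC(C)=CCC[C@H](C)/C=C/c1c(OCOC)cc2c(c1OCOC)C3(SCCCS3)C[C@@H](c4ccc(OCOC)c(OCOC)c4)O2 | intermediate
18 | (2S)-2-[3,4-bis(methoxymethoxy)phenyl]-6-[(S,E)-3,7-dimethylocta-1,6-dienyl]-5,7-bis(methoxymethoxy)chroman-4-one | CC(C)=CCC[C@H](C)/C=C/c1c(OCOC)cc2c(c1OCOC)C(=O)C[C@@H](c1ccc(OCOC)c(OCOC)c1)O2 | intermediate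
19 | (2S)-2-[3,4-bis(trimethylsilyloxy)phenyl]-6-[(S,E)-3,7-dimethylocta-1,6-dienyl]-5,7-bis(trimethylsilyloxy)chroman-4-one | CC(C)=CCC[C@H](C)/C=C/c1c(O[Si](C)(C)C)cc2c(c1O[Si](C)(C)C)C(=O)C[C@@H](c1ccc(O[Si](C)(C)C)c(O[Si](C)(C)C)c1)O2 | intermediate
20 | (2S)-2-(3,4-dihydroxyphenyl)-6-[(S,E)-3,7-dimethylocta-1,6-dienyl]-5,7-dihydroxychroman-4-one (CNP0230070.1) | CC(C)=CCC[C@H](C)/C=C/c1c(O)cc2c(c1O)C(=O)C[C@@H](c1ccc(O)c(O)c1)O2 | target

## Step count and least certain steps

Total: 13 steps. Longest linear sequence: 11 steps (steps 1–7 and 10–13). The oxirane branch is steps 8 and 9.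

**Step 10 (key step).** The second lithiation of the hindered, electron-rich dithiane may be incomplete. The labile oxirane would then meet unreacted base or lithium salts and isomerise or open at the benzylic carbon, and any surplus n-BuLi could metalate the allylic C3' position.
Fallback, from 10 back to 16, using a monoanion in place of the dianion:
- The phenol of 10 is silylated (TBSCl, imidazole, DMF) to the O-tert-butyldimethylsilyl ether F1.
- One equivalent of n-BuLi (THF, −30 °C) gives the monoanion, which opens 14 to the silylated adduct F2.
- Buffered fluoride (TBAF, AcOH, THF) removes the silyl group from whichever oxygen it ends on and returns 16.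

**Step 11.** The oxyphosphonium intermediate may ionise at the benzylic carbon, which bears a para-oxygenated ring. This would cost inversion fidelity, and elimination to a styrene could also compete.
Fallback, from 16 back to 18, bypassing 17 and closing the O1–C2 bond at a trigonal carbon under catalyst control:
- The dithiane of 16 is hydrolysed (MeI, CaCO3, aq. MeCN) to the β-hydroxy ketone F3.
- Mild acid (PPTS, toluene, 40 °C) dehydrates F3 to the (E)-2'-hydroxychalcone F4.
- An enantioselective intramolecular oxa-Michael addition under a cinchona-alkaloid-derived bifunctional thiourea base then gives 18.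
- Catalyst control of this cyclisation is less dependable than Mitsunobu inversion, which is why it is held in reserve.

**Step 7.** The Lewis acid with the dithiol may cleave a MOM ether, or the thiol may add to the styrene or the trisubstituted alkene by an acid-promoted or radical path.
Fallback, from 8 directly to 10, with no aldehyde, acid or free thiol:
- 1,3-Dithiane and N-chlorosuccinimide (CH2Cl2, −70 °C) give the chlorosulfonium salt, which is treated with phenol 8 and then Et3N.
- The aryloxysulfonium ylide undergoes a [2,3]-sigmatropic (Sommelet–Hauser-type) shift to the ortho carbon, and rearomatisation gives 10.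

**Step 4.** The very electron-rich benzylic position may ionise before elimination. The C1' cation could then be captured by the C6'=C7' alkene (six-membered cation–olefin cyclisation) or by the sulfamate.
Fallback, from 3 back to 7, forming the C6–C1' bond and the alkene in one event without a benzylic cation:
- Aryllithium 5 is quenched with I2 to give the aryl iodide F5.
- A Heck reaction of F5 with (S)-3,7-dimethylocta-1,6-diene (the alkene labelled A5) gives 7, with zerovalent palladium formed from Pd(OAc)2 under phase-transfer conditions (Pd(OAc)2, n-Bu4NCl, NaHCO3, DMF, 70 °C).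
- The price is the risk of double-bond migration discussed under Alternative 2.

**Step 9.** The para-oxygenated aryl oxirane may solvolyse at the benzylic carbon or rearrange to the arylacetaldehyde during basic closure, concentration or storage.
Fallback, from 12 back to 16, without ever isolating the oxirane:
- The transfer hydrogenation is run alone and the stable chlorohydrin 13 is isolated.
- Compound 13 is deprotonated with one equivalent of n-BuLi at −78 °C and the lithium alkoxide is added to the dilithio species 15.
- On warming, the alkoxide closes to 14 in the flask, or the carbanion displaces chloride directly. Either way the same C3–C4 bond forms without touching the stereocentre, and the route is rejoined at 16.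

## Further compounds

F1 | step 10 | 2-{6-(tert-butyldimethylsilyloxy)-3-[(S,E)-3,7-dimethylocta-1,6-dienyl]-2,4-bis(methoxymethoxy)phenyl}-1,3-dithiane | CC(C)=CCC[C@H](C)/C=C/c1c(OCOC)cc(O[Si](C)(C)C(C)(C)C)c(C2SCCCS2)c1OCOC
F2 | step 10 | (1R)-1-[3,4-bis(methoxymethoxy)phenyl]-2-{2-[6-(tert-butyldimethylsilyloxy)-3-((S,E)-3,7-dimethylocta-1,6-dienyl)-2,4-bis(methoxymethoxy)phenyl]-1,3-dithian-2-yl}ethan-1-ol | CC(C)=CCC[C@H](C)/C=C/c1c(OCOC)cc(O[Si](C)(C)C(C)(C)C)c(C2(C[C@H](c3ccc(OCOC)c(OCOC)c3)O)SCCCS2)c1OCOC
F3 | step 11 | (3R)-3-[3,4-bis(methoxymethoxy)phenyl]-1-{3-[(S,E)-3,7-dimethylocta-1,6-dienyl]-6-hydroxy-2,4-bis(methoxymethoxy)phenyl}-3-hydroxypropan-1-one | CC(C)=CCC[C@H](C)/C=C/c1c(OCOC)cc(O)c(C(=O)C[C@H](c2ccc(OCOC)c(OCOC)c2)O)c1OCOC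
F4 | step 11 | (E)-3-[3,4-bis(methoxymethoxy)phenyl]-1-{3-[(S,E)-3,7-dimethylocta-1,6-dienyl]-6-hydroxy-2,4-bis(methoxymethoxy)phenyl}prop-2-en-1-one | CC(C)=CCC[C@H](C)/C=C/c1c(OCOC)cc(O)c(C(=O)/C=C/c2ccc(OCOC)c(OCOC)c2)c1OCOC
F0 | step 7 | none | none
F5 | step 4 | 2-iodo-1,3-bis(methoxymethoxy)-5-(triisopropylsilyloxy)benzene | COCOc1cc(O[Si](C(C)C)(C(C)C)C(C)C)cc(OCOC)c1I
F0 | step 9 | none | none
A1 | alternative 1 | (S)-2-[3,4-bis(tert-butyldimethylsilyloxy)phenyl]-6-(2-diazoacetyl)-2,3-dihydro-4H-pyran-4-one | [N-]=[N+]=CC(=O)C1=CC(=O)C[C@@H](c2ccc(O[Si](C)(C)C(C)(C)C)c(O[Si](C)(C)C(C)(C)C)c2)O1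
A2 | alternative 1 | (S,E)-[(5,9-dimethyldeca-3,8-dien-1-yn-1-yl)oxy]triisopropylsilane | CC(C)=CCC[C@H](C)/C=C/C#CO[Si](C(C)C)(C(C)C)C(C)C
A3 | alternative 1 | (2S)-2-[3,4-bis(tert-butyldimethylsilyloxy)phenyl]-6-[(S,E)-3,7-dimethylocta-1,6-dienyl]-5-hydroxy-7-(triisopropylsilyloxy)chroman-4-one | CC(C)=CCC[C@H](C)/C=C/c1c(O[Si](C(C)C)(C(C)C)C(C)C)cc2c(c1O)C(=O)C[C@@H](c1ccc(O[Si](C)(C)C(C)(C)C)c(O[Si](C)(C)C(C)(C)C)c1)O2
A4 | alternative 2 | (2S)-2-[3,4-bis(methoxymethoxy)phenyl]-5-hydroxy-6-iodo-7-(methoxymethoxy)chroman-4-one | COCOc1cc2c(c(O)c1I)C(=O)C[C@@H](c1ccc(OCOC)c(OCOC)c1)O2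
A5 | alternative 2 | (S)-3,7-dimethylocta-1,6-diene ((S)-β-citronellene) | CC(C)=CCC[C@H](C)C=C
A6 | alternative 2 | (2S)-2-[3,4-bis(methoxymethoxy)phenyl]-6-[(S,E)-3,7-dimethylocta-1,6-dienyl]-5-hydroxy-7-(methoxymethoxy)chroman-4-one | CC(C)=CCC[C@H](C)/C=C/c1c(OCOC)cc2c(c1O)C(=O)C[C@@H](c1ccc(OCOC)c(OCOC)c1)O2
A7 | alternative 3 | racemic (E)-2-(3-chlorobut-1-enyl)-1,3-bis(methoxymethoxy)-5-(triisopropylsilyloxy)benzene | CC(Cl)/C=C/c1c(OCOC)cc(O[Si](C(C)C)(C(C)C)C(C)C)cc1OCOC
A8 | alternative 3 | (4-methylpent-3-enyl)zinc bromide | CC(C)=CCC[Zn]Br
A9 | alternative 3 | (S,E)-2-(3,7-dimethylocta-1,6-dienyl)-1,3-bis(methoxymethoxy)-5-(triisopropylsilyloxy)benzene | CC(C)=CCC[C@H](C)/C=C/c1c(OCOC)cc(O[Si](C(C)C)(C(C)C)C(C)C)cc1OCOC
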